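**Retrosynthetic overview**

1. Serrulatane numbering is used. Ring A = C4a, C5–C8, C8a (C19 = carboxyl carbon on C6, O7, O8). Ring B = C1–C4, C4a, C8a (C20 = methyl on C1, O3 = acetate oxygen, C11 = side-chain methine on C4).
2. Endgame: the O3 acetate comes from the triol acid by peracetylation and selective solvolysis of the two aryl acetates. Ring A is bought as methyl 2,3-dihydroxybenzoate. Ring B is the only ring formed and is closed last.
3. Key disconnection C8a–C1: radical hydroarylation of an open-chain homoallylic alcohol. H• goes to the vinyl terminus (this makes C20), and the C1 radical closes ring B on the unfunctionalised C8a–H and sets C1. The substrate is only isomerised.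
4. Enabling feature: in ring A, C8a is para to C6–C19(=O) and ortho to O8, so it is the one C–H carbon matched to a nucleophilic carbon radical (a polar Friedel–Crafts closure would choose C5, para to O8). C1 is 1,3 to O3, so the radical precursor is simply the allyl adduct of an aldehyde. The peri contacts C20/O8 and C11/C5–H fix C1.
5. C2–C3 is made by reagent-controlled allylboration. C4–C4a is made by organocatalytic α-arylation of (S)-citronellal, whose C1, C2 and C3–C10 become C3, C4 and the whole C11–C18 side chain (10 of the 20 skeletal carbons and the C11 stereocentre come from the chiral pool).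

Key step: step 6

Remark: (S)-citronellal, methyl 2,3-dihydroxybenzoate, both enantiomers of the imidazolidinone catalyst and both enantiomers of B-allyldiisopinocampheylborane are taken as commercially available. Aldehyde 7 is used without storage because its C4–H is acidic.

**Step 1**
Reactants: 1 methyl 2,3-dihydroxybenzoate
Product: 2 methyl 2,3-dihydroxy-5-iodobenzoate
Conditions: NIS (1.05 equiv), CF3CO2H (10 mol %), MeCN, 0 °C to rt
Reagents that add atoms: N-iodosuccinimide O=C1CCC(=O)N1I
Why: Electrophilic aromatic iodination should go to benzoate C5 (the later C4a), which is para to the 2-OH and the only free position meta to the ester, the same site at which 2,3-dihydroxybenzoates are brominated and sulfonated.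

**Step 2**
Reactants: 2 methyl 2,3-dihydroxy-5-iodobenzoate
Product: 3 methyl 5-iodo-2,3-bis(methylsulfonyloxy)benzoate
Conditions: MsCl (2.5 equiv), Et3N (3 equiv), CH2Cl2, 0 °C
Reagents that add atoms: methanesulfonyl chloride CS(=O)(=O)Cl
Why: Standard O-sulfonylation gives mesylates that tolerate the strong acid of step 3 and the amine and borane reagents of steps 4 and 5, make ring A electron-poor for step 6, and are removed by hydroxide in step 7.

**Step 3**
Reactants: 3 methyl 5-iodo-2,3-bis(methylsulfonyloxy)benzoate
Product: 5 [3-methoxycarbonyl-4,5-bis(methylsulfonyloxy)phenyl](2,4,6-trimethylphenyl)iodonium triflate, via hydroxy(triflyloxy)iodoarene 4 (not isolated)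
Conditions: mCPBA (1.1 equiv), mesitylene (1.1 equiv), TfOH (2 equiv), CH2Cl2, 0 °C to 40 °C; precipitation with Et2O
Reagents that add atoms: mesitylene Cc1cc(C)cc(C)c1; trifluoromethanesulfonic acid O=S(=O)(O)C(F)(F)F
Why: This is the one-pot diaryliodonium triflate synthesis, in which the electron-poor aryl iodide is oxidised to the trivalent iodine species 4, which substitutes mesitylene electrophilically, and the mesityl group later serves as the non-transferred dummy ligand.

**Step 4**
Reactants: 5 [3-methoxycarbonyl-4,5-bis(methylsulfonyloxy)phenyl](2,4,6-trimethylphenyl)iodonium triflate; 6 (S)-citronellal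
Product: 7 methyl 5-[(2S,3S)-3,7-dimethyl-1-oxooct-6-en-2-yl]-2,3-bis(methylsulfonyloxy)benzoate
Conditions: CuBr (10 mol %), (2R,5R)-5-benzyl-2-tert-butyl-3-methylimidazolidin-4-one·Cl3CCO2H (10 mol %), NaHCO3 (1.5 equiv), toluene/Et2O 2:1, 23 °C; short silica plug, used at once
Reagents that add atoms: none
Why: In this organocatalytic α-arylation of an aldehyde with a diaryliodonium salt (enamine plus copper catalysis), the E-enamine of 6 turns away from the tert-butyl group and the benzyl group of the (2R,5R) catalyst blocks the Si face of C4, so the aryl–copper species (trivalent copper) should deliver the unhindered aryl group to the Re face and set (4S), with the remote C11 methyl having little say.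

**Step 5**
Reactants: 7 methyl 5-[(2S,3S)-3,7-dimethyl-1-oxooct-6-en-2-yl]-2,3-bis(methylsulfonyloxy)benzoate
Product: 9 methyl 5-[(4R,5S,6S)-4-hydroxy-6,10-dimethylundeca-1,9-dien-5-yl]-2,3-bis(methylsulfonyloxy)benzoate, via diisopinocampheylborinate 8 (not isolated)
Conditions: B-allyldiisopinocampheylborane derived from (−)-α-pinene (1.3 equiv, salt-free), Et2O/pentane, −78 °C; then NaBO3·4H2O, THF/H2O, rt
Reagents that add atoms: B-allyldiisopinocampheylborane from (−)-α-pinene C=CCB([C@H]1C[C@H]2C[C@@H]([C@@H]1C)C2(C)C)[C@H]1C[C@H]2C[C@@H]([C@@H]1C)C2(C)C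
Why: In this Brown allylboration through a closed Zimmerman–Traxler chair, the reagent from (−)-α-pinene attacks the Re face of the aldehyde irrespective of the α-stereocentre and sets (3R), and because no Lewis acid or base is present neither the carbonyl-ene cyclisation typical of citronellal-type aldehydes nor epimerisation at C4 should intervene.

**Step 6**
Reactants: 9 methyl 5-[(4R,5S,6S)-4-hydroxy-6,10-dimethylundeca-1,9-dien-5-yl]-2,3-bis(methylsulfonyloxy)benzoate
Product: 12 methyl (5R,7R,8S)-7-hydroxy-5-methyl-8-[(2S)-6-methylhept-5-en-2-yl]-3,4-bis(methylsulfonyloxy)-5,6,7,8-tetrahydronaphthalene-2-carboxylate, via C1 radical 10 (not isolated), via cyclohexadienyl radical 11 (not isolated)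
Conditions: [N,N'-bis(3,5-di-tert-butylsalicylidene)-2,3-dimethylbutane-2,3-diaminato]cobalt (5 mol %), N-fluoro-2,4,6-trimethylpyridinium triflate (2 equiv), (HMe2Si)2O (2 equiv), PhCF3 (0.02 M), Ar, rt
Reagents that add atoms: none
Why: The cobalt hydride formed from the divalent cobalt salen complex, the N–F oxidant and the silane delivers H• to the unhindered terminus C20 (metal-hydride hydrogen atom transfer, MHAT, Markovnikov sense) to give the nucleophilic secondary radical 10, which adds to C8a, and the cyclohexadienyl radical 11 is then oxidised by trivalent cobalt and loses its C8a proton to collidine, so that 9 is simply isomerised to 12. The closest known reaction type is the cobalt-salen/N-fluoropyridinium/hydrosilane hydroarylation of unactivated terminal alkenes to six-membered benzo-fused rings, together with MHAT-initiated radical cyclisations that terminate on electron-poor arenes. Ring B closes in the six-membered ortho mode of homolytic aromatic substitution, exo with respect to the former alkene (C20 stays outside the ring), while the five-membered ipso attack at C4a is reversible and unproductive. C1 is controlled by the two existing ring-B stereocentres through a chair-like transition state in which the C4 side chain sits axial to avoid C5–H, O3 is then equatorial, and C20 must also be axial because an equatorial methyl group would collide with O8, which places C20 trans to both the side chain and O3, that is (1R). The step needs C8a over C5, and ring A secures this because C8a is para to the C19 carbonyl (where acceptor-substituted arenes take up nucleophilic alkyl radicals best) and ortho to O8 (the position heteroatom substituents favour), whereas C5 is para to O8 (the position they disfavour) and flanked by the bulkier ester, and the two mesylates also switch off any cationic Friedel–Crafts pathway, which would prefer C5. The step also needs the vinyl group over C14=C15, which follows from the steric demand of the salen cobalt hydride (CH2= termini react much faster than trisubstituted alkenes) and from the absence of any acid that could protonate the more basic trisubstituted alkene, and O3–H cannot compete because it could only form an oxetane.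

**Step 7**
Reactants: 12 methyl (5R,7R,8S)-7-hydroxy-5-methyl-8-[(2S)-6-methylhept-5-en-2-yl]-3,4-bis(methylsulfonyloxy)-5,6,7,8-tetrahydronaphthalene-2-carboxylate
Product: 13 (5R,7R,8S)-3,4,7-trihydroxy-5-methyl-8-[(2S)-6-methylhept-5-en-2-yl]-5,6,7,8-tetrahydronaphthalene-2-carboxylic acid
Conditions: KOH (10 equiv), 1,4-dioxane/H2O 2:1 (degassed), 70 °C; then 1 M HCl to pH 2
Reagents that add atoms: potassium hydroxide [K+].[OH-]
Why: Saponification of the methyl ester and hydroxide cleavage of both aryl mesylates (S–O scission) should occur in one operation without touching the alkene or any stereocentre, and the methanol-free, oxygen-free medium avoids formation of methyl mesylate and oxidation of the catecholate.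

**Step 8**
Reactants: 13 (5R,7R,8S)-3,4,7-trihydroxy-5-methyl-8-[(2S)-6-methylhept-5-en-2-yl]-5,6,7,8-tetrahydronaphthalene-2-carboxylic acid
Product: 14 (5R,7R,8S)-3,4,7-triacetoxy-5-methyl-8-[(2S)-6-methylhept-5-en-2-yl]-5,6,7,8-tetrahydronaphthalene-2-carboxylic acid
Conditions: Ac2O (6 equiv), pyridine, DMAP (10 mol %), CH2Cl2, 0 °C to rt; aqueous work-up
Reagents that add atoms: acetic anhydride CC(=O)OC(C)=O
Why: Exhaustive DMAP-catalysed acetylation needs no selectivity, since the two phenols react at once and DMAP drives the hindered equatorial O3–H to completion with retention at C3.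

**Step 9**
Reactants: 14 (5R,7R,8S)-3,4,7-triacetoxy-5-methyl-8-[(2S)-6-methylhept-5-en-2-yl]-5,6,7,8-tetrahydronaphthalene-2-carboxylic acid
Product: 15 (5R,7R,8S)-7-acetoxy-3,4-dihydroxy-5-methyl-8-[(2S)-6-methylhept-5-en-2-yl]-5,6,7,8-tetrahydronaphthalene-2-carboxylic acid (3-acetoxy-7,8-dihydroxyserrulat-14-en-19-oic acid, the target)
Conditions: NH4OAc (10 equiv), MeOH/H2O 4:1, rt; dilute citric acid work-up
Reagents that add atoms: none
Why: Chemoselective solvolysis of aryl acetates under near-neutral ammonium acetate catalysis should remove only the O7 and O8 acetates (phenoxide is the better leaving group and the O7 acetate is further activated by the neighbouring carboxylate) and leave the secondary alkyl acetate at O3 untouched.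

**Compound list**

1 | methyl 2,3-dihydroxybenzoate | COC(=O)c1cccc(O)c1O | starting material
2 | methyl 2,3-dihydroxy-5-iodobenzoate | COC(=O)c1cc(I)cc(O)c1O | intermediate
3 | methyl 5-iodo-2,3-bis(methylsulfonyloxy)benzoate | COC(=O)c1cc(I)cc(OS(C)(=O)=O)c1OS(C)(=O)=O | intermediate
4 | methyl 5-[hydroxy(trifluoromethylsulfonyloxy)-λ3-iodanyl]-2,3-bis(methylsulfonyloxy)benzoate (not isolated) | COC(=O)c1cc(I(O)OS(=O)(=O)C(F)(F)F)cc(OS(C)(=O)=O)c1OS(C)(=O)=O | intermediate
5 | [3-methoxycarbonyl-4,5-bis(methylsulfonyloxy)phenyl](2,4,6-trimethylphenyl)iodonium triflate | COC(=O)c1cc([I+]c2c(C)cc(C)cc2C)cc(OS(C)(=O)=O)c1OS(C)(=O)=O.[O-]S(=O)(=O)C(F)(F)F | intermediate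
6 | (S)-citronellal, (3S)-3,7-dimethyloct-6-enal | O=CC[C@@H](C)CCC=C(C)C | starting material
7 | methyl 5-[(2S,3S)-3,7-dimethyl-1-oxooct-6-en-2-yl]-2,3-bis(methylsulfonyloxy)benzoate | O=C[C@H](c1cc(OS(C)(=O)=O)c(OS(C)(=O)=O)c(C(=O)OC)c1)[C@@H](C)CCC=C(C)C | intermediate
8 | O3-diisopinocampheylborinate of 9 (not isolated) | O(B([C@H]1C[C@H]2C[C@@H]([C@@H]1C)C2(C)C)[C@H]1C[C@H]2C[C@@H]([C@@H]1C)C2(C)C)[C@H](CC=C)[C@H](c1cc(OS(C)(=O)=O)c(OS(C)(=O)=O)c(C(=O)OC)c1)[C@@H](C)CCC=C(C)C | intermediate
9 | methyl 5-[(4R,5S,6S)-4-hydroxy-6,10-dimethylundeca-1,9-dien-5-yl]-2,3-bis(methylsulfonyloxy)benzoate | O[C@H](CC=C)[C@H](c1cc(OS(C)(=O)=O)c(OS(C)(=O)=O)c(C(=O)OC)c1)[C@@H](C)CCC=C(C)C | intermediate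
10 | secondary C1 radical formed by H• addition to C20 of 9 (not isolated) | O[C@H](C[CH]C)[C@H](c1cc(OS(C)(=O)=O)c(OS(C)(=O)=O)c(C(=O)OC)c1)[C@@H](C)CCC=C(C)C | intermediate
11 | cyclohexadienyl radical formed by attack of C1 on C8a, C8a–H on the face of the C4 side chain, spin on C4a, C6 and C8 (not isolated) | O[C@@H]1C[C@@H](C)[C@H]2C(OS(C)(=O)=O)=C(OS(C)(=O)=O)[C](C(=O)OC)C=C2[C@@H]1[C@@H](C)CCC=C(C)C | intermediate
12 | methyl (5R,7R,8S)-7-hydroxy-5-methyl-8-[(2S)-6-methylhept-5-en-2-yl]-3,4-bis(methylsulfonyloxy)-5,6,7,8-tetrahydronaphthalene-2-carboxylate | O[C@@H]1C[C@@H](C)c2c(cc(C(=O)OC)c(OS(C)(=O)=O)c2OS(C)(=O)=O)[C@@H]1[C@@H](C)CCC=C(C)C | intermediate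
13 | (5R,7R,8S)-3,4,7-trihydroxy-5-methyl-8-[(2S)-6-methylhept-5-en-2-yl]-5,6,7,8-tetrahydronaphthalene-2-carboxylic acid | O[C@@H]1C[C@@H](C)c2c(cc(C(=O)O)c(O)c2O)[C@@H]1[C@@H](C)CCC=C(C)C | intermediate
14 | (5R,7R,8S)-3,4,7-triacetoxy-5-methyl-8-[(2S)-6-methylhept-5-en-2-yl]-5,6,7,8-tetrahydronaphthalene-2-carboxylic acid | CC(=O)O[C@@H]1C[C@@H](C)c2c(cc(C(=O)O)c(OC(C)=O)c2OC(C)=O)[C@@H]1[C@@H](C)CCC=C(C)C | intermediate
15 | (5R,7R,8S)-7-acetoxy-3,4-dihydroxy-5-methyl-8-[(2S)-6-methylhept-5-en-2-yl]-5,6,7,8-tetrahydronaphthalene-2-carboxylic acid | CC(=O)O[C@@H]1C[C@@H](C)c2c(cc(C(=O)O)c(O)c2O)[C@@H]1[C@@H](C)CCC=C(C)C | target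

Total step count: 9. Longest linear sequence: 9 steps (1 to 15; 6 enters at step 4).

**Steps most likely to fail**

**Step 6.**
- *What may go wrong:* Hydrogen-atom transfer may also reach C14=C15. The terminal alkene may chain-walk to the internal allylic alcohol before the slow addition to ring A takes place. The alkylcobalt species may also be diverted into polar trapping.
- *Fallback (sets out from 9, returns at 13):* Radical generation is separated from alkene differentiation.
  - A Tsuji–Wacker oxidation (PdCl2, CuCl, O2, DMF/H2O), which ignores trisubstituted alkenes, gives the β-hydroxy methyl ketone F1.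
  - An Evans–Tishchenko reduction (SmI2 cat., CH3CHO, THF, −10 °C) gives the anti 3-acetoxy 1-alcohol F2.
  - An Appel reaction (I2, PPh3, imidazole, toluene) gives the secondary C1 iodide F3.
  - Pd(PPh3)4 and K3PO4 in dioxane at 100 °C (palladium-catalysed ring-forming aromatic C–H alkylation with unactivated alkyl halides, a radical process started by zerovalent palladium) generate the same C1 radical. This closes the same C8a–C1 bond under the same controls and gives the tetralin acetate F4.
  - KOH under the conditions of step 7 converts F4 into 13.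

**Step 4.**
- *What may go wrong:* The C4 configuration may erode, because the benzylic α-hydrogen next to an electron-poor aryl group enolises during a slow reaction of the β-branched aldehyde or during isolation.
- *Fallback (sets out from 5 and 6, returns at 7):* The aldehyde is not isolated. The finished reaction mixture is treated with NaBH4 in MeOH at 0 °C, which locks C4 in the configurationally stable primary alcohol F5. The minor C4 epimer is removed by chromatography at this stage. Dess–Martin periodinane with NaHCO3 in CH2Cl2 then regenerates 7 under neutral conditions directly before step 5.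

**Step 5.**
- *What may go wrong:* Reagent control may be insufficient if the intrinsic facial bias of the α-aryl aldehyde opposes the borane, which would lead to poor facial selectivity at C3.
- *Fallback (sets out from 7, returns at 9):* C3 is set by ketone reduction instead of by C–C bond formation.
  - Uncatalysed addition of allylboronic acid pinacol ester (toluene, rt, neutral) gives the C3-epimeric homoallylic alcohols F6.
  - Buffered Dess–Martin oxidation gives the β,γ-unsaturated ketone F7.
  - Corey–Bakshi–Shibata reduction follows, with (S)-2-methyl-CBS-oxazaborolidine and catecholborane in toluene at −78 °C. Catecholborane does not hydroborate the alkenes at this temperature. The catalyst differentiates the small allyl CH2 from the large CH(aryl)(alkyl) group and should give the (3R) alcohol 9.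

**Further compounds**

F1 | step 6 | methyl 5-[(4R,5S,6S)-4-hydroxy-6,10-dimethyl-2-oxoundec-9-en-5-yl]-2,3-bis(methylsulfonyloxy)benzoate | O[C@H](CC(C)=O)[C@H](c1cc(OS(C)(=O)=O)c(OS(C)(=O)=O)c(C(=O)OC)c1)[C@@H](C)CCC=C(C)C
F2 | step 6 | methyl 5-[(2S,4R,5S,6S)-4-acetoxy-2-hydroxy-6,10-dimethylundec-9-en-5-yl]-2,3-bis(methylsulfonyloxy)benzoate | CC(=O)O[C@H](C[C@H](C)O)[C@H](c1cc(OS(C)(=O)=O)c(OS(C)(=O)=O)c(C(=O)OC)c1)[C@@H](C)CCC=C(C)C
F3 | step 6 | methyl 5-[(2R,4R,5S,6S)-4-acetoxy-2-iodo-6,10-dimethylundec-9-en-5-yl]-2,3-bis(methylsulfonyloxy)benzoate | CC(=O)O[C@H](C[C@@H](C)I)[C@H](c1cc(OS(C)(=O)=O)c(OS(C)(=O)=O)c(C(=O)OC)c1)[C@@H](C)CCC=C(C)C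
F4 | step 6 | methyl (5R,7R,8S)-7-acetoxy-5-methyl-8-[(2S)-6-methylhept-5-en-2-yl]-3,4-bis(methylsulfonyloxy)-5,6,7,8-tetrahydronaphthalene-2-carboxylate | CC(=O)O[C@@H]1C[C@@H](C)c2c(cc(C(=O)OC)c(OS(C)(=O)=O)c2OS(C)(=O)=O)[C@@H]1[C@@H](C)CCC=C(C)C
F5 | step 4 | methyl 5-[(2S,3S)-1-hydroxy-3,7-dimethyloct-6-en-2-yl]-2,3-bis(methylsulfonyloxy)benzoate | OC[C@H](c1cc(OS(C)(=O)=O)c(OS(C)(=O)=O)c(C(=O)OC)c1)[C@@H](C)CCC=C(C)C
F6 | step 5 | methyl 5-[(5S,6S)-4-hydroxy-6,10-dimethylundeca-1,9-dien-5-yl]-2,3-bis(methylsulfonyloxy)benzoate, mixture of C4 epimers of the chain (C3 of the target) | OC(CC=C)[C@H](c1cc(OS(C)(=O)=O)c(OS(C)(=O)=O)c(C(=O)OC)c1)[C@@H](C)CCC=C(C)C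
F7 | step 5 | methyl 5-[(5S,6S)-6,10-dimethyl-4-oxoundeca-1,9-dien-5-yl]-2,3-bis(methylsulfonyloxy)benzoate | O=C(CC=C)[C@H](c1cc(OS(C)(=O)=O)c(OS(C)(=O)=O)c(C(=O)OC)c1)[C@@H](C)CCC=C(C)C
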